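**Plan**

- Retrosynthetic cuts, in order: the three O–Si bonds; the C8–C(=O) bond of the enone; ring A at C5–C6, C7–C8 and C4a–C5 (plus C8–C8a, which a Wolff shift makes); the acetyl–pyran bond; the O1–C(sp2) bond of the pyran ring; the two C–Me bonds and the CH2–alkyne bond back to methyl (R)-glycidate.
- Enabling feature: ring A carries oxygen on C5, C7 and C8a in a 1,3,5 pattern and shares C4a–C8a with the pyran ring. C8a and C4a are therefore the enol ether carbons of a dihydropyran-6-yl ketene, and C6/C7 with the methoxy group are methoxyacetylene.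
- Forward order: the pyran ring is built first (epoxide alkynylation, Grignard addition, 6-endo cycloisomerisation), then acetylated and converted to the diazo ketone. Ring A is then closed onto it by a photochemical ketene benzannulation. The cinnamoyl chain carrying ring B is attached at C8 by directed lithiation, and all silyl groups are removed last.
- Stereochemistry: C3 (R) comes from methyl (R)-glycidate and is never a reacting centre; the E enone comes from a Horner–Wadsworth–Emmons reaction.

Key step: step 9

**Route**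

Step 1
Reactants: 1 methyl (R)-glycidate; 2 trimethylsilylacetylene
Product: 4 methyl (2R)-2-hydroxy-5-(trimethylsilyl)pent-4-ynoate, via lithium (trimethylsilyl)acetylide 3 (not isolated)
Conditions: 2, n-BuLi, THF, −78 °C; BF3·OEt2; then 1, −78 °C
Reagents that add atoms: none
Why: The BF3-activated lithium acetylide should open the epoxide at its unsubstituted carbon faster than it attacks the ester at −78 °C (Yamaguchi–Hirao alkynylation), and since C2 is not involved the R configuration is carried over unchanged.

Step 2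
Reactants: 4 methyl (2R)-2-hydroxy-5-(trimethylsilyl)pent-4-ynoate
Product: 5 methyl (2R)-2-(tert-butyldimethylsilyloxy)-5-(trimethylsilyl)pent-4-ynoate
Conditions: TBSCl, imidazole, DMF, rt
Reagents that add atoms: tert-butyldimethylsilyl chloride, CC(C)(C)[Si](C)(C)Cl
Why: Imidazole-promoted silylation of a secondary alcohol is routine and too weakly basic to epimerise the α-oxy ester.

Step 3
Reactants: 5 methyl (2R)-2-(tert-butyldimethylsilyloxy)-5-(trimethylsilyl)pent-4-ynoate
Product: 6 (3R)-3-(tert-butyldimethylsilyloxy)-2-methyl-6-(trimethylsilyl)hex-5-yn-2-ol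
Conditions: MeMgBr (3 equiv), THF, 0 °C → rt
Reagents that add atoms: methylmagnesium bromide, C[Mg]Br
Why: Double Grignard addition to the ester should give the tertiary carbinol; the intermediate methyl ketone is consumed faster than it enolises, so the adjacent stereocentre is kept, and both silyl groups are inert.

Step 4
Reactants: 6 (3R)-3-(tert-butyldimethylsilyloxy)-2-methyl-6-(trimethylsilyl)hex-5-yn-2-ol
Product: 7 (3R)-3-(tert-butyldimethylsilyloxy)-2-methylhex-5-yn-2-ol
Conditions: K2CO3 (cat.), MeOH, rt
Reagents that add atoms: none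
Why: Methanolysis of the alkynyl C–Si bond (protodesilylation) is selective because an alkyl tert-butyldimethylsilyl ether does not react with K2CO3 in methanol at room temperature.

Step 5
Reactants: 7 (3R)-3-(tert-butyldimethylsilyloxy)-2-methylhex-5-yn-2-ol
Product: 8 (3R)-3-(tert-butyldimethylsilyloxy)-2,2-dimethyl-3,4-dihydro-2H-pyran
Conditions: W(CO)6 (25 mol %), Et3N, THF, hν (350 nm), 60 °C
Reagents that add atoms: none
Why: Photolysis of W(CO)6 gives W(CO)5(THF), which converts the terminal alkyne into a tungsten vinylidene; the tertiary hydroxyl adds to its electrophilic α-carbon in the 6-endo sense and amine-assisted protodemetalation releases the cyclic enol ether (tungsten-catalysed alkynol cycloisomerisation), with the gem-dimethyl group favouring closure.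

Step 6
Reactants: 8 (3R)-3-(tert-butyldimethylsilyloxy)-2,2-dimethyl-3,4-dihydro-2H-pyran
Product: 10 1-[(3R)-3-(tert-butyldimethylsilyloxy)-2,2-dimethyl-3,4-dihydro-2H-pyran-6-yl]ethanone, via 6-lithio dihydropyran 9 (not isolated)
Conditions: t-BuLi, THF, −78 → 0 °C; then MeC(O)N(OMe)Me, −78 °C → rt
Reagents that add atoms: N-methoxy-N-methylacetamide, CC(=O)N(C)OC
Why: Oxygen-directed vinylic α-lithiation of a cyclic enol ether followed by acylation with a Weinreb amide should stop at the ketone, because the chelated tetrahedral adduct survives until work-up (Weinreb ketone synthesis).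

Step 7
Reactants: 10 1-[(3R)-3-(tert-butyldimethylsilyloxy)-2,2-dimethyl-3,4-dihydro-2H-pyran-6-yl]ethanone
Product: 12 2-diazo-1-[(3R)-3-(tert-butyldimethylsilyloxy)-2,2-dimethyl-3,4-dihydro-2H-pyran-6-yl]ethanone, via trifluoroacetyl diketone 11 (not isolated)
Conditions: LiN(SiMe3)2, THF, −78 °C; CF3CO2CH2CF3; volatiles removed; then MsN3, Et3N, H2O, MeCN, rt
Reagents that add atoms: methanesulfonyl azide, CS(=O)(=O)N=[N+]=[N-]
Why: Detrifluoroacetylative diazo transfer: the kinetic methyl enolate is trifluoroacetylated, the resulting 1,3-diketone accepts the diazo group from the sulfonyl azide and then loses the trifluoroacetyl group, all under basic conditions that leave the enol ether and the silyl ether intact.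

Step 8
Reactants: 13 chloroacetaldehyde dimethyl acetal
Product: 16 methoxyacetylene, via (Z)-1-chloro-2-methoxyethene 14 (not isolated), via sodium methoxyacetylide 15 (not isolated)
Conditions: NaNH2 (3 equiv), liq. NH3, −33 °C; then sat. aq NaCl, −70 °C → rt, distilled into a cold trap
Reagents that add atoms: none
Why: Two successive base-induced eliminations (methanol, then HCl) are the classical preparation of alkoxyacetylenes, and the product is stored as its sodium acetylide until the cold aqueous quench.

Step 9
Reactants: 12 2-diazo-1-[(3R)-3-(tert-butyldimethylsilyloxy)-2,2-dimethyl-3,4-dihydro-2H-pyran-6-yl]ethanone; 16 methoxyacetylene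
Product: 21 (3R)-3-(tert-butyldimethylsilyloxy)-7-methoxy-2,2-dimethylchroman-5-ol, via pyranyl vinylketene 17 (not isolated), via vinylcyclobutenone 18 (not isolated), via dienylketene 19 (not isolated), via cyclohexadienone 20 (not isolated)
Conditions: 16 (3 equiv), ClCH2CH2Cl, hν (254 nm, sealed quartz tube), rt; then 80 °C
Reagents that add atoms: none
Why: Light expels N2 from 12 and the pyranyl group shifts to the former diazo carbon (photochemical Wolff rearrangement, forming C8–C8a) to give vinylketene 17, whose C=C=O unit adds methoxyacetylene in a [2+2] cycloaddition to give cyclobutenone 18 (C5–C6 and C7–C8). Reversible four-electron electrocyclic opening of 18 gives dienylketene 19, and a thermal disrotatory six-electron electrocyclisation joins the ketene carbon to the enol ether β-carbon (C4a–C5), closing ring A as dienone 20, which tautomerises to the phenol. This is the Danheiser benzannulation in its diazo ketone form, known for α,β-unsaturated diazo ketones with alkoxy- and siloxyalkynes. No stereocentre is formed, and C3 lies outside the reacting π system and keeps its R configuration. The selectivity required is the orientation of the [2+2] step: the oxygen lone pair makes the unsubstituted alkyne carbon the nucleophile, so it bonds to the ketene carbonyl carbon and the methoxy group ends on C7, meta to the new C5 hydroxyl. The ring oxygen already on the enol ether carbon fixes O1 on C8a.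

Step 10
Reactants: 21 (3R)-3-(tert-butyldimethylsilyloxy)-7-methoxy-2,2-dimethylchroman-5-ol
Product: 22 (3R)-3-(tert-butyldimethylsilyloxy)-7-methoxy-2,2-dimethyl-5-(triisopropylsilyloxy)chroman
Conditions: TIPSCl, imidazole, DMF, rt
Reagents that add atoms: triisopropylsilyl chloride, CC(C)[Si](Cl)(C(C)C)C(C)C
Why: Phenol silylation under imidazole catalysis installs a bulky group that resists n-BuLi and blocks C6 in the lithiation that follows.

Step 11
Reactants: 23 4-(tert-butyldimethylsilyloxy)benzaldehyde; 24 diethyl [2-(methoxy(methyl)amino)-2-oxoethyl]phosphonate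
Product: 25 (E)-3-[4-(tert-butyldimethylsilyloxy)phenyl]-N-methoxy-N-methylprop-2-enamide
Conditions: NaH, THF, 0 °C → rt
Reagents that add atoms: none
Why: The Horner–Wadsworth–Emmons reaction of a stabilised phosphonate anion with an aromatic aldehyde should give the E-configured unsaturated amide under thermodynamic control, and the aryl silyl ether tolerates the anion.

Step 12
Reactants: 22 (3R)-3-(tert-butyldimethylsilyloxy)-7-methoxy-2,2-dimethyl-5-(triisopropylsilyloxy)chroman; 25 (E)-3-[4-(tert-butyldimethylsilyloxy)phenyl]-N-methoxy-N-methylprop-2-enamide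
Product: 27 (E)-1-[(3R)-3-(tert-butyldimethylsilyloxy)-7-methoxy-2,2-dimethyl-5-(triisopropylsilyloxy)chroman-8-yl]-3-[4-(tert-butyldimethylsilyloxy)phenyl]prop-2-en-1-one, via 8-lithio chroman 26 (not isolated)
Conditions: n-BuLi, TMEDA, THF, 0 °C; then 25, −78 → 0 °C
Reagents that add atoms: none
Why: Directed ortho-metalation should remove H8, which is flanked by the C7 methoxy oxygen and the ring oxygen O1 that together hold lithium, while H6 is shielded by the bulky, poorly coordinating silyloxy group; the aryllithium then adds 1,2 to the Weinreb amide to give a chelate that releases the ketone only on work-up, with the E alkene unchanged.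

Step 13
Reactants: 27 (E)-1-[(3R)-3-(tert-butyldimethylsilyloxy)-7-methoxy-2,2-dimethyl-5-(triisopropylsilyloxy)chroman-8-yl]-3-[4-(tert-butyldimethylsilyloxy)phenyl]prop-2-en-1-one
Product: 28 (E)-1-[(3R)-3,5-dihydroxy-7-methoxy-2,2-dimethylchroman-8-yl]-3-(4-hydroxyphenyl)prop-2-en-1-one
Conditions: Bu4NF (excess), THF, 0 °C → rt; then AcOH
Reagents that add atoms: none
Why: Fluoride-induced desilylation cleaves both aryl silyl ethers quickly and the secondary alkyl silyl ether more slowly; the ketone has no free ortho hydroxyl (its neighbours are OMe and O1), so flavanone closure cannot occur, and C3 is unaffected.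

**Compound list**

1 | methyl (R)-glycidate | COC(=O)[C@H]1CO1 | starting material
2 | trimethylsilylacetylene | C[Si](C)(C)C#C | starting material
3 | lithium (trimethylsilyl)acetylide | C[Si](C)(C)C#C[Li] | intermediate
4 | methyl (2R)-2-hydroxy-5-(trimethylsilyl)pent-4-ynoate | COC(=O)[C@H](O)CC#C[Si](C)(C)C | intermediate
5 | methyl (2R)-2-(tert-butyldimethylsilyloxy)-5-(trimethylsilyl)pent-4-ynoate | COC(=O)[C@H](O[Si](C)(C)C(C)(C)C)CC#C[Si](C)(C)C | intermediate
6 | (3R)-3-(tert-butyldimethylsilyloxy)-2-methyl-6-(trimethylsilyl)hex-5-yn-2-ol | CC(C)(O)[C@H](O[Si](C)(C)C(C)(C)C)CC#C[Si](C)(C)C | intermediate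
7 | (3R)-3-(tert-butyldimethylsilyloxy)-2-methylhex-5-yn-2-ol | CC(C)(O)[C@H](O[Si](C)(C)C(C)(C)C)CC#C | intermediate
8 | (3R)-3-(tert-butyldimethylsilyloxy)-2,2-dimethyl-3,4-dihydro-2H-pyran | C1=CC[C@@H](O[Si](C)(C)C(C)(C)C)C(C)(C)O1 | intermediate
9 | [(3R)-3-(tert-butyldimethylsilyloxy)-2,2-dimethyl-3,4-dihydro-2H-pyran-6-yl]lithium | [Li]C1=CC[C@@H](O[Si](C)(C)C(C)(C)C)C(C)(C)O1 | intermediate
10 | 1-[(3R)-3-(tert-butyldimethylsilyloxy)-2,2-dimethyl-3,4-dihydro-2H-pyran-6-yl]ethanone | CC(=O)C1=CC[C@@H](O[Si](C)(C)C(C)(C)C)C(C)(C)O1 | intermediate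
11 | 4,4,4-trifluoro-1-[(3R)-3-(tert-butyldimethylsilyloxy)-2,2-dimethyl-3,4-dihydro-2H-pyran-6-yl]butane-1,3-dione (present as its lithium enolate) | O=C(CC(=O)C(F)(F)F)C1=CC[C@@H](O[Si](C)(C)C(C)(C)C)C(C)(C)O1 | intermediate
12 | 2-diazo-1-[(3R)-3-(tert-butyldimethylsilyloxy)-2,2-dimethyl-3,4-dihydro-2H-pyran-6-yl]ethanone | [N-]=[N+]=CC(=O)C1=CC[C@@H](O[Si](C)(C)C(C)(C)C)C(C)(C)O1 | intermediate
13 | chloroacetaldehyde dimethyl acetal (2-chloro-1,1-dimethoxyethane) | COC(CCl)OC | starting material
14 | (Z)-1-chloro-2-methoxyethene | CO/C=C\Cl | intermediate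
15 | sodium methoxyacetylide | [Na+].[C-]#COC | intermediate
16 | methoxyacetylene | COC#C | intermediate
17 | 2-[(3R)-3-(tert-butyldimethylsilyloxy)-2,2-dimethyl-3,4-dihydro-2H-pyran-6-yl]ethenone | O=C=CC1=CC[C@@H](O[Si](C)(C)C(C)(C)C)C(C)(C)O1 | intermediate
18 | 3-methoxy-4-[(3R)-3-(tert-butyldimethylsilyloxy)-2,2-dimethyl-3,4-dihydro-2H-pyran-6-yl]cyclobut-2-en-1-one (both epimers at C4 of the four-membered ring) | COC1=CC(=O)C1C2=CC[C@@H](O[Si](C)(C)C(C)(C)C)C(C)(C)O2 | intermediate
19 | (3E)-3-methoxy-4-[(3R)-3-(tert-butyldimethylsilyloxy)-2,2-dimethyl-3,4-dihydro-2H-pyran-6-yl]buta-1,3-dien-1-one | O=C=C/C(OC)=C\C1=CC[C@@H](O[Si](C)(C)C(C)(C)C)C(C)(C)O1 | intermediate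
20 | (3R)-3-(tert-butyldimethylsilyloxy)-7-methoxy-2,2-dimethyl-2,3,4,4a-tetrahydro-5H-chromen-5-one (both epimers at C4a) | COC1=CC(=O)C2C[C@@H](O[Si](C)(C)C(C)(C)C)C(C)(C)OC2=C1 | intermediate
21 | (3R)-3-(tert-butyldimethylsilyloxy)-7-methoxy-2,2-dimethylchroman-5-ol | COc1cc(O)c2c(c1)OC(C)(C)[C@H](O[Si](C)(C)C(C)(C)C)C2 | intermediate
22 | (3R)-3-(tert-butyldimethylsilyloxy)-7-methoxy-2,2-dimethyl-5-(triisopropylsilyloxy)chroman | COc1cc(O[Si](C(C)C)(C(C)C)C(C)C)c2c(c1)OC(C)(C)[C@H](O[Si](C)(C)C(C)(C)C)C2 | intermediate
23 | 4-(tert-butyldimethylsilyloxy)benzaldehyde | O=Cc1ccc(O[Si](C)(C)C(C)(C)C)cc1 | starting material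
24 | diethyl [2-(methoxy(methyl)amino)-2-oxoethyl]phosphonate | CCOP(=O)(CC(=O)N(C)OC)OCC | starting material
25 | (E)-3-[4-(tert-butyldimethylsilyloxy)phenyl]-N-methoxy-N-methylprop-2-enamide | CON(C)C(=O)/C=C/c1ccc(O[Si](C)(C)C(C)(C)C)cc1 | intermediate
26 | [(3R)-3-(tert-butyldimethylsilyloxy)-7-methoxy-2,2-dimethyl-5-(triisopropylsilyloxy)chroman-8-yl]lithium | COc1cc(O[Si](C(C)C)(C(C)C)C(C)C)c2c(c1[Li])OC(C)(C)[C@H](O[Si](C)(C)C(C)(C)C)C2 | intermediate
27 | (E)-1-[(3R)-3-(tert-butyldimethylsilyloxy)-7-methoxy-2,2-dimethyl-5-(triisopropylsilyloxy)chroman-8-yl]-3-[4-(tert-butyldimethylsilyloxy)phenyl]prop-2-en-1-one | COc1cc(O[Si](C(C)C)(C(C)C)C(C)C)c2c(c1C(=O)/C=C/c1ccc(O[Si](C)(C)C(C)(C)C)cc1)OC(C)(C)[C@H](O[Si](C)(C)C(C)(C)C)C2 | intermediate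
28 | (E)-1-[(3R)-3,5-dihydroxy-7-methoxy-2,2-dimethylchroman-8-yl]-3-(4-hydroxyphenyl)prop-2-en-1-one | COc1cc(O)c2c(c1C(=O)/C=C/c1ccc(O)cc1)OC(C)(C)[C@H](O)C2 | target

**Step count**

Total: 13 steps. Longest linear sequence: 11 steps (steps 1–7, 9, 10, 12 and 13, from methyl (R)-glycidate); steps 8 and 11 are side branches.

**Steps most likely to fail**

1. Step 9. The low-boiling ynol ether may escape or polymerise under irradiation, so that the ketene dimerises or acylates phenol already formed instead of entering the [2+2] step. The fallback sets out from 16: deprotonation with n-BuLi in THF at −78 °C and quenching with Me3SiCl should give the higher-boiling (methoxyethynyl)trimethylsilane F1, which can be used in large excess and heated without loss. Irradiation of 12 with F1 followed by heating should give, with the same orientation (silicon sits on the nucleophilic alkyne carbon), (3R)-3-(tert-butyldimethylsilyloxy)-7-methoxy-2,2-dimethyl-6-(trimethylsilyl)chroman-5-ol F2, whose ortho silyl group also shields the phenol from ketene. Ipso-protodesilylation of the electron-rich ring with CF3CO2H in CH2Cl2 at 0 °C brings the route back to 21.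

2. Step 12. Deprotonation may occur partly at C6 or be too slow, and the hindered aryllithium may be consumed by side reactions before it is acylated. The fallback sets out from 22: electrophilic bromination with NBS in CH2Cl2 at −78 → 0 °C should take place at the unshielded, doubly activated C8 to give (3R)-8-bromo-3-(tert-butyldimethylsilyloxy)-7-methoxy-2,2-dimethyl-5-(triisopropylsilyloxy)chroman F3. Bromine–lithium exchange with t-BuLi (2 equiv) in THF at −78 °C then generates the C8 anion regiospecifically within minutes, and addition of 25 returns the route to 27.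

3. Step 5. Addition of the hindered tertiary hydroxyl to the tungsten vinylidene may be slow, allowing exo closure or alkyne oligomerisation to take over. The fallback sets out from 7: anti-Markovnikov hydroboration of the alkyne with dicyclohexylborane in THF at 0 °C and oxidation with NaBO3·4H2O should give the aldehyde, which closes to the lactol (5R)-5-(tert-butyldimethylsilyloxy)-6,6-dimethyltetrahydro-2H-pyran-2-ol F4 (both anomers). Mesylation and elimination with MsCl and Et3N in CH2Cl2 (0 °C → reflux) dehydrates it to 8.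

**Further compounds**

F1 | step 9 | (methoxyethynyl)trimethylsilane | COC#C[Si](C)(C)C
F2 | step 9 | (3R)-3-(tert-butyldimethylsilyloxy)-7-methoxy-2,2-dimethyl-6-(trimethylsilyl)chroman-5-ol | COc1c([Si](C)(C)C)c(O)c2c(c1)OC(C)(C)[C@H](O[Si](C)(C)C(C)(C)C)C2
F3 | step 12 | (3R)-8-bromo-3-(tert-butyldimethylsilyloxy)-7-methoxy-2,2-dimethyl-5-(triisopropylsilyloxy)chroman | COc1cc(O[Si](C(C)C)(C(C)C)C(C)C)c2c(c1Br)OC(C)(C)[C@H](O[Si](C)(C)C(C)(C)C)C2
F4 | step 5 | (5R)-5-(tert-butyldimethylsilyloxy)-6,6-dimethyltetrahydro-2H-pyran-2-ol | OC1CC[C@@H](O[Si](C)(C)C(C)(C)C)C(C)(C)O1
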